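## Retrosynthetic overview

1. The furan C3–CH2 bond is made last by B-alkyl Suzuki–Miyaura coupling of a terminal alkene with 3-bromofuran; the furan ring is bought intact.
2. The free CO2H and that terminal alkene both come from zinc opening of a γ-iodolactone that masks them.
3. The (Z)-trisubstituted enoate comes from Still–Gennari olefination of an aldehyde with an α-homoprenyl phosphonate, itself made by alkylating the parent phosphonoacetate.
4. The aldehyde comes from aldehyde-selective Wacker oxidation of the free allyl arm of the iodolactone.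
5. The iodolactone comes from catalytic enantioselective iodolactonisation that differentiates the two enantiotopic allyl groups of achiral 2-allylpent-4-enoic acid (key step, sets the only stereocentre). Ring order: the γ-lactone is the only ring built (first step) and is opened again in the fifth step.

Assumption: compounds 1, 4, 5 and 11 are bought; in step 1 whichever pseudo-enantiomer of the catalyst delivers the drawn lactone is used.

Note on descriptors: the stereocentre keeps the same spatial arrangement from 2 to 13. It reads S in 2, 3, 9 and 10 and R in 12 and 13 only because the CIP ranking of its two arms changes.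

## Route

Step 1
Reactants: 1 2-(prop-2-en-1-yl)pent-4-enoic acid (diallylacetic acid)
Product: 2 (3S,5R)-5-(iodomethyl)-3-(prop-2-en-1-yl)oxolan-2-one
Conditions: (DHQ)2PHAL or (DHQD)2PHAL (10 mol %, the one that gives the (3S,5R)-lactone), N-iodosuccinimide (1.2 equiv), CHCl3/n-hexane 1:1, −40 °C, dark; SiO2 chromatography to remove the cis lactone
Reagents that add atoms: N-iodosuccinimide, O=C1CCC(=O)N1I
Why: Proposed new method: enantioselective desymmetrising 5-exo iodolactonisation, in which the acid sits as a hydrogen-bonded ion pair on a quinuclidine nitrogen of the dimeric cinchona catalyst while the iodine donor is activated in the same pocket, so that iodonium formation and anti attack of the carboxylate take place on one face of one of the two enantiotopic allyl groups and fix C3 (S) and C5 (R) in one event; the closest known reaction types are bis(cinchona)-PHAL-catalysed halolactonisation of pent-4-enoic acids, catalytic desymmetrising halolactonisation of prochiral dialkynyl acids and auxiliary-directed group-selective iodolactonisation of diallylacetamides.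

Step 2
Reactants: 2 (3S,5R)-5-(iodomethyl)-3-(prop-2-en-1-yl)oxolan-2-one
Product: 3 3-[(3S,5R)-5-(iodomethyl)-2-oxooxolan-3-yl]propanal
Conditions: PdCl2(PhCN)2 (10 mol %), CuCl2·2H2O (10 mol %), AgNO2 (5 mol %), O2 (1 atm), t-BuOH/MeNO2 15:1, 23 °C
Reagents that add atoms: dioxygen, O=O
Why: Nitrite-modified aldehyde-selective Wacker oxidation puts the oxygen on the terminal carbon of the unbiased monosubstituted alkene, and the neutral conditions leave the lactone, the primary iodide and both stereocentres untouched.

Step 3
Reactants: 4 methyl 2-[bis(2,2,2-trifluoroethoxy)phosphoryl]acetate; 5 5-bromo-2-methylpent-2-ene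
Product: 7 methyl 2-[bis(2,2,2-trifluoroethoxy)phosphoryl]-6-methylhept-5-enoate (racemic), via sodium phosphonoacetate carbanion 6 (not isolated)
Conditions: NaH (1.05 equiv), THF/DMSO, 0 °C; then 5 (1.2 equiv), NaI (0.2 equiv), 50 °C
Reagents that add atoms: none
Why: SN2 C-alkylation of the stabilised phosphonoacetate carbanion with in-situ iodide exchange, where the hindered mono-alkylated product resists a second alkylation and its new stereocentre is racemic and erased in the olefination.

Step 4
Reactants: 3 3-[(3S,5R)-5-(iodomethyl)-2-oxooxolan-3-yl]propanal; 7 methyl 2-[bis(2,2,2-trifluoroethoxy)phosphoryl]-6-methylhept-5-enoate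
Product: 9 methyl (2Z)-5-[(3S,5R)-5-(iodomethyl)-2-oxooxolan-3-yl]-2-(4-methylpent-3-en-1-yl)pent-2-enoate, via potassium phosphonate carbanion 8 (not isolated)
Conditions: 7 (1.3 equiv), KN(SiMe3)2 (1.2 equiv), 18-crown-6 (4 equiv), THF, −78 °C; then 3, −78 °C
Reagents that add atoms: none
Why: Still–Gennari variant of the Horner–Wadsworth–Emmons olefination, in which the electron-poor trifluoroethyl phosphonate with a crown-separated potassium ion eliminates from the kinetic adduct to give the (Z)-enoate with CO2Me cis to the chain, the base being fully consumed by 7 before the aldehyde arrives so that the lactone centres are not enolised.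

Step 5
Reactants: 9 methyl (2Z)-5-[(3S,5R)-5-(iodomethyl)-2-oxooxolan-3-yl]-2-(4-methylpent-3-en-1-yl)pent-2-enoate
Product: 10 (2S,5Z)-6-(methoxycarbonyl)-10-methyl-2-(prop-2-en-1-yl)undeca-5,9-dienoic acid
Conditions: Zn dust (activated, 10 equiv), AcOH/THF 1:4, 23 °C
Reagents that add atoms: none
Why: Zinc-mediated reductive β-elimination (the reverse of the iodolactonisation) reduces the C–I bond and expels the carboxylate, which regenerates the allyl group and the free acid, erases C5 and leaves the α-stereocentre, the enoate and the prenyl alkene untouched because no base is present.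

Step 6
Reactants: 10 (2S,5Z)-6-(methoxycarbonyl)-10-methyl-2-(prop-2-en-1-yl)undeca-5,9-dienoic acid; 11 3-bromofuran
Product: 13 (2R,5Z)-2-[3-(furan-3-yl)propyl]-6-(methoxycarbonyl)-10-methylundeca-5,9-dienoic acid (target CNP0196614.2), via bis-boryl hydroboration adduct 12 (not isolated)
Conditions: 9-BBN-H (2.4 equiv B–H), THF, 0 → 23 °C; then 11 (1.5 equiv), PdCl2(dppf) (5 mol %; dppf = 1,1'-bis(diphenylphosphino)ferrocene), K3PO4 (3 M aq, 4 equiv), DMF, 50 °C; citric acid work-up to pH 4
Reagents that add atoms: none
Why: Anti-Markovnikov hydroboration followed by B-alkyl Suzuki–Miyaura coupling, in which one equivalent of borane is taken up by the acid as an acyloxyborane, the second adds only to the monosubstituted alkene (the trisubstituted alkenes and the enoate react far more slowly) and the primary alkylborane then transfers to the furylpalladium bromide formed from 11, the stereocentre not being involved.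

## Compound list

1 | 2-(prop-2-en-1-yl)pent-4-enoic acid | C=CCC(CC=C)C(=O)O | starting material
2 | (3S,5R)-5-(iodomethyl)-3-(prop-2-en-1-yl)oxolan-2-one | C=CC[C@H]1C[C@H](CI)OC1=O | intermediate
3 | 3-[(3S,5R)-5-(iodomethyl)-2-oxooxolan-3-yl]propanal | O=CCC[C@H]1C[C@H](CI)OC1=O | intermediate
4 | methyl 2-[bis(2,2,2-trifluoroethoxy)phosphoryl]acetate | COC(=O)CP(=O)(OCC(F)(F)F)OCC(F)(F)F | starting material
5 | 5-bromo-2-methylpent-2-ene | CC(C)=CCCBr | starting material
6 | sodium 1-[bis(2,2,2-trifluoroethoxy)phosphoryl]-2-methoxy-2-oxoethan-1-ide | COC(=O)[CH-]P(=O)(OCC(F)(F)F)OCC(F)(F)F.[Na+] | intermediate (not isolated)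
7 | methyl 2-[bis(2,2,2-trifluoroethoxy)phosphoryl]-6-methylhept-5-enoate (racemic) | COC(=O)C(CCC=C(C)C)P(=O)(OCC(F)(F)F)OCC(F)(F)F | intermediate
8 | potassium 2-[bis(2,2,2-trifluoroethoxy)phosphoryl]-1-methoxy-6-methyl-1-oxohept-5-en-2-ide | COC(=O)[C-](CCC=C(C)C)P(=O)(OCC(F)(F)F)OCC(F)(F)F.[K+] | intermediate (not isolated)
9 | methyl (2Z)-5-[(3S,5R)-5-(iodomethyl)-2-oxooxolan-3-yl]-2-(4-methylpent-3-en-1-yl)pent-2-enoate | COC(=O)/C(=C\CC[C@H]1C[C@H](CI)OC1=O)CCC=C(C)C | intermediate
10 | (2S,5Z)-6-(methoxycarbonyl)-10-methyl-2-(prop-2-en-1-yl)undeca-5,9-dienoic acid | COC(=O)/C(=C\CC[C@@H](CC=C)C(=O)O)CCC=C(C)C | intermediate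
11 | 3-bromofuran | Brc1ccoc1 | starting material
12 | 9-borabicyclo[3.3.1]nonan-9-yl (2R,5Z)-2-[3-(9-borabicyclo[3.3.1]nonan-9-yl)propyl]-6-(methoxycarbonyl)-10-methylundeca-5,9-dienoate | COC(=O)/C(=C\CC[C@@H](CCCB1C2CCCC1CCC2)C(=O)OB1C2CCCC1CCC2)CCC=C(C)C | intermediate (not isolated)
13 | (2R,5Z)-2-[3-(furan-3-yl)propyl]-6-(methoxycarbonyl)-10-methylundeca-5,9-dienoic acid | COC(=O)/C(=C\CC[C@@H](CCCc1ccoc1)C(=O)O)CCC=C(C)C | target

## Step count and risks

Total steps: 6. Longest linear sequence: 5 (steps 1, 2, 4, 5, 6).

**Step 1 (most likely to fail).** Known halolactonisation catalysts control the face of an unactivated monosubstituted alkene poorly, so the ee and the trans/cis ratio of 2 may be low. Unwanted stereoisomers can be returned to 1 with Zn/AcOH. The fallback replaces catalyst control by auxiliary control and sets out from 1: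
- Compound 1 is coupled with trans-2,5-bis(methoxymethyl)pyrrolidine of the required handedness (EDC·HCl, HOBt, i-Pr2NEt, CH2Cl2) to give the amide 1-[trans-2,5-bis(methoxymethyl)pyrrolidin-1-yl]-2-(prop-2-en-1-yl)pent-4-en-1-one F1.
- Treatment with I2 (3 equiv) in THF/H2O at 0–23 °C lets the amide oxygen cyclise onto the iodonium ion. Allylic 1,3-strain holds the α-hydrogen in the amide plane, which gives the trans lactone.
- The C2-symmetric auxiliary distinguishes the two diastereotopic allyl groups. The enantiomer that gives 2 would need to be identified experimentally.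
- The iminium lactone is hydrolysed in the same pot, releasing the recoverable auxiliary, and the fallback comes back to the route at 2.

**Step 2.** The methyl ketone regioisomer may form, and the primary iodide may not tolerate the silver and copper salts. The fallback sets out from 2 and uses hydroboration and alcohol oxidation instead of direct palladium oxidation:
- 9-BBN-H in THF at 0 → 23 °C gives the borane (3S,5R)-3-[3-(9-borabicyclo[3.3.1]nonan-9-yl)propyl]-5-(iodomethyl)oxolan-2-one F2, which is not isolated.
- Oxidation with NaBO3·4H2O in THF/H2O gives the alcohol (3S,5R)-3-(3-hydroxypropyl)-5-(iodomethyl)oxolan-2-one F3.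
- Dess–Martin periodinane with NaHCO3 in CH2Cl2 then gives the aldehyde, and the fallback comes back to the route at 3.

**Step 6.** The free acid consumes borane and may be reduced slowly, and 3-bromofuran is volatile and slow in oxidative addition. The fallback sets out from 10 and protects the acid for the coupling:
- Esterification with 2-(trimethylsilyl)ethanol (EDC·HCl, DMAP, CH2Cl2) gives 2-(trimethylsilyl)ethyl (2S,5Z)-6-(methoxycarbonyl)-10-methyl-2-(prop-2-en-1-yl)undeca-5,9-dienoate F4.
- 9-BBN-H (1.2 equiv) in THF gives the borane 2-(trimethylsilyl)ethyl (2R,5Z)-2-[3-(9-borabicyclo[3.3.1]nonan-9-yl)propyl]-6-(methoxycarbonyl)-10-methylundeca-5,9-dienoate F5, which is not isolated.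
- Coupling with 11 (PdCl2(dppf), K3PO4 aq, DMF, 50 °C) gives 2-(trimethylsilyl)ethyl (2R,5Z)-2-[3-(furan-3-yl)propyl]-6-(methoxycarbonyl)-10-methylundeca-5,9-dienoate F6.
- Bu4NF in THF at 0 °C cleaves only the silylethyl ester, and the fallback comes back to the route at 13.

## Further compounds

F1 | step 1 | 1-[trans-2,5-bis(methoxymethyl)pyrrolidin-1-yl]-2-(prop-2-en-1-yl)pent-4-en-1-one (one enantiomer; configuration of the auxiliary not encoded in the SMILES) | COCC1CCC(COC)N1C(=O)C(CC=C)CC=C
F2 | step 2 | (3S,5R)-3-[3-(9-borabicyclo[3.3.1]nonan-9-yl)propyl]-5-(iodomethyl)oxolan-2-one | C1CCC2CCCC1B2CCC[C@H]1C[C@H](CI)OC1=O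
F3 | step 2 | (3S,5R)-3-(3-hydroxypropyl)-5-(iodomethyl)oxolan-2-one | OCCC[C@H]1C[C@H](CI)OC1=O
F4 | step 6 | 2-(trimethylsilyl)ethyl (2S,5Z)-6-(methoxycarbonyl)-10-methyl-2-(prop-2-en-1-yl)undeca-5,9-dienoate | COC(=O)/C(=C\CC[C@@H](CC=C)C(=O)OCC[Si](C)(C)C)CCC=C(C)C
F5 | step 6 | 2-(trimethylsilyl)ethyl (2R,5Z)-2-[3-(9-borabicyclo[3.3.1]nonan-9-yl)propyl]-6-(methoxycarbonyl)-10-methylundeca-5,9-dienoate | COC(=O)/C(=C\CC[C@@H](CCCB1C2CCCC1CCC2)C(=O)OCC[Si](C)(C)C)CCC=C(C)C
F6 | step 6 | 2-(trimethylsilyl)ethyl (2R,5Z)-2-[3-(furan-3-yl)propyl]-6-(methoxycarbonyl)-10-methylundeca-5,9-dienoate | COC(=O)/C(=C\CC[C@@H](CCCc1ccoc1)C(=O)OCC[Si](C)(C)C)CCC=C(C)C
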